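Ring A (C1–C5, C10) is disconnected at its quaternary C4: the C18 carboxyl carbon is treated as a former ring member. The key step is a Favorskii ring contraction of a seven-membered 4-chloro-4-methyl ketone (ring C10=C1–C2–C3–C18(=O)–C4–C5). In one operation it forms the C3–C4 bond, expels C18 as the ester on C4 and fixes C4 by inversion, with the C1=C10 alkene already in place. The cycloheptenone comes from a catalyst-controlled Rh–vinylcarbenoid [4+3] cycloaddition (cyclopropanation/Cope) onto a ring-B vinylcyclohexene, which sets C5. C8 and C9 come from asymmetric conjugate addition/enolate trapping of 2-methylcyclohexenone, and the side chain from a B-alkyl Suzuki coupling.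

Key step: step 13

Convention: halimane numbering throughout (ring A = C1–C5, C10; ring B = C5–C10; side chain C11–C16; C18 = carboxyl carbon); in the seven-membered intermediates the ring carbon between C3 and C4 is already called C18. β is the face of H-5 and of the C9 side chain, α that of the C8 and C9 methyl groups.

Assumption: in the two catalyst-controlled steps (5 and 10) the ligand antipode that gives the configuration drawn is the one used.

Step 1
Reactants: 1 but-2-yn-1-ol
Product: 2 tert-butyl(but-2-yn-1-yloxy)diphenylsilane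
Conditions: TBDPSCl, imidazole, CH2Cl2, 0 °C → rt
Reagents that add atoms: tert-butyl(chloro)diphenylsilane, CC(C)(C)[Si](Cl)(c1ccccc1)c1ccccc1
Why: Imidazole-mediated O-silylation of a primary alcohol; TBDPS is chosen because it must later survive acid methanolysis, hot chloride and alkoxide and still leave with fluoride.

Step 2
Reactants: 2 tert-butyl(but-2-yn-1-yloxy)diphenylsilane
Product: 4 (E)-tert-butyl[(3-iodobut-2-en-1-yl)oxy]diphenylsilane, via vinylzirconocene 3 (not isolated)
Conditions: Cp2Zr(H)Cl (excess), THF, 50 °C; then I2, 0 °C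
Reagents that add atoms: iodine, II
Why: Hydrozirconation is a syn addition and, with excess reagent and warming, should equilibrate zirconium to the less hindered carbon next to the methyl group, and iodinolysis with retention then gives the E 3-iodo isomer.

Step 3
Reactants: 5 methyl 3-oxopentanoate
Product: 6 methyl 2-diazo-3-oxopentanoate
Conditions: 4-acetamidobenzenesulfonyl azide, Et3N, MeCN, 0 °C → rt
Reagents that add atoms: 4-acetamidobenzenesulfonyl azide, CC(=O)Nc1ccc(cc1)S(=O)(=O)N=[N+]=[N-]
Why: Regitz diazo transfer to the active methylene group of a β-keto ester.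

Step 4
Reactants: 6 methyl 2-diazo-3-oxopentanoate
Product: 7 methyl (Z)-3-[(tert-butyldimethylsilyl)oxy]-2-diazopent-3-enoate
Conditions: TBSOTf, Et3N, CH2Cl2, 0 °C
Reagents that add atoms: tert-butyldimethylsilyl trifluoromethanesulfonate, CC(C)(C)[Si](C)(C)OS(=O)(=O)C(F)(F)F
Why: Soft enolisation/O-silylation of the ketone should give the Z siloxyvinyl diazoacetate, with the methyl group cis to oxygen and away from the diazoester carbon.

Step 5
Reactants: 8 2-methylcyclohex-2-en-1-one
Product: 10 (2R,3R)-2-(1-hydroxyethyl)-2,3-dimethylcyclohexan-1-one (ring methyls cis; carbinol epimers), via aluminium enolate 9 (not isolated)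
Conditions: Me3Al, CuTC (2 mol %), chiral BINOL-derived phosphoramidite (4 mol %), Et2O, −30 °C; then MeCHO, −78 → −30 °C; aq. Rochelle salt
Reagents that add atoms: trimethylaluminium, C[Al](C)C; acetaldehyde, CC=O
Why: Copper-catalysed asymmetric conjugate addition sets C8 (R) under ligand control, and the aldol reaction of the aluminium enolate should occur anti to the new C8 methyl group (pseudo-axial through allylic strain), which sets C9 with the two methyls cis; the carbinol centre is removed in step 6.

Step 6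
Reactants: 10 (2R,3R)-2-(1-hydroxyethyl)-2,3-dimethylcyclohexan-1-one
Product: 11 (2S,3R)-2-ethenyl-2,3-dimethylcyclohexan-1-one
Conditions: Martin sulfurane, CH2Cl2, 0 °C → rt
Reagents that add atoms: none
Why: Dehydration of a secondary alcohol with Martin sulfurane; the α-carbon is quaternary, so elimination can only run toward the methyl group and gives the vinyl ketone.

Step 7
Reactants: 11 (2S,3R)-2-ethenyl-2,3-dimethylcyclohexan-1-one; 4 (E)-tert-butyl[(3-iodobut-2-en-1-yl)oxy]diphenylsilane
Product: 13 (2S,3R)-2-[(3E)-5-(tert-butyldiphenylsilyloxy)-3-methylpent-3-en-1-yl]-2,3-dimethylcyclohexan-1-one, via B-alkyl-9-BBN borane 12 (not isolated)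
Conditions: 9-BBN, THF, rt; then 4, Pd(dppf)Cl2 (5 mol %), AsPh3, Cs2CO3, DMF–H2O, rt
Reagents that add atoms: none
Why: Anti-Markovnikov hydroboration of the monosubstituted alkene (expected to outpace reduction of the hindered ketone) followed by B-alkyl Suzuki–Miyaura coupling, which retains the E geometry of the vinyl iodide.

Step 8
Reactants: 13 ring-B ketone
Product: 15 (5R,6S)-6-[(3E)-5-(tert-butyldiphenylsilyloxy)-3-methylpent-3-en-1-yl]-5,6-dimethylcyclohex-1-en-1-yl trifluoromethanesulfonate, via potassium enolate 14 (not isolated)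
Conditions: KHMDS, THF, −78 °C; then PhNTf2, −78 → 0 °C
Reagents that add atoms: N-phenylbis(trifluoromethanesulfonimide), O=S(=O)(N(c1ccccc1)S(=O)(=O)C(F)(F)F)C(F)(F)F
Why: Enolate O-triflation; only C5 carries α-hydrogens because C9 is quaternary, so a single enol triflate can form.

Step 9
Reactants: 15 enol triflate
Product: 16 (5R,6S)-1-ethenyl-6-[(3E)-5-(tert-butyldiphenylsilyloxy)-3-methylpent-3-en-1-yl]-5,6-dimethylcyclohex-1-ene
Conditions: tributyl(vinyl)stannane, Pd(PPh3)4 (5 mol %), LiCl, THF, reflux
Reagents that add atoms: tributyl(vinyl)stannane, C=C[Sn](CCCC)(CCCC)CCCC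
Why: LiCl-promoted Stille coupling of a vinyl triflate with a vinylstannane gives the C5=C10–C1=C2 diene.

Step 10
Reactants: 16 diene; 7 methyl (Z)-3-[(tert-butyldimethylsilyl)oxy]-2-diazopent-3-enoate
Product: 18 seven-membered cycloadduct (ring C10=C1–C2H2–C3(CO2Me)=C18(OTBS)–C4H(α-Me)–C5(β-H) fused to ring B), via cis-divinylcyclopropane 17 (not isolated)
Conditions: Rh2(PTAD)4 (1 mol %, enantiomer chosen for the required C5 configuration), hexanes, −40 °C → rt, slow addition of 7 (1.5 equiv); then 40 °C
Reagents that add atoms: none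
Why: Rhodium vinylcarbenoid cyclopropanation of the terminal vinyl group (catalyst-controlled, the two alkenyl groups cis) followed by boat Cope rearrangement (formal [4+3] cycloaddition); the cyclopropane configuration is transferred to C5 (H-5 β) and the outward methyl group ends cis to C6.

Step 11
Reactants: 18 seven-membered cycloadduct
Product: 20 seven-membered ketone (ring C10=C1–C2H2–C3H2–C18(=O)–C4H(α-Me)–C5(β-H)), via β-keto ester 19 (not isolated)
Conditions: CSA (cat.), MeOH–CH2Cl2, 0 °C; evaporate; then LiCl, H2O, DMSO, 130 °C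
Reagents that add atoms: none
Why: Acid methanolysis cleaves the labile silyl enol ether (the alkyl TBDPS ether is far slower) and Krapcho dealkoxycarbonylation removes the ester of the β-keto ester; C4 may epimerise here, but both epimers serve in step 12.

Step 12
Reactants: 20 seven-membered ketone
Product: 22 4β-chloro-4α-methyl seven-membered ketone (Cl cis to H-5), via TMS enol ether 21 (not isolated)
Conditions: TMSCl, Et3N, DMF, 80 °C; then NCS, THF, 0 °C
Reagents that add atoms: N-chlorosuccinimide, O=C1CCC(=O)N1Cl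
Why: Thermodynamic silyl enol ether formation places the double bond toward the more substituted C4, and electrophilic α-chlorination by NCS is expected anti to C6, which allylic 1,2-strain with the C4 methyl should turn pseudo-axial, so that chlorine ends β; any C3 chloride from the minor enol ether would be removed by chromatography.

Step 13
Reactants: 22 4β-chloro-4α-methyl seven-membered ketone
Product: 24 2-(trimethylsilyl)ethyl 15-(tert-butyldiphenylsilyloxy)-ent-halima-1(10),13E-dien-18-oate, via cyclopropanone 23 (not isolated)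
Conditions: TMSCH2CH2ONa (3 equiv, from TMSCH2CH2OH and NaH), Et2O, 0 °C → rt
Reagents that add atoms: 2-(trimethylsilyl)ethanol (as its sodium alkoxide), C[Si](C)(C)CCO
Why: The alkoxide enolises C3, and in ether the enolate should close onto C4 by backside displacement of the tertiary chloride (3-exo-tet) to cyclopropanone 23; a second alkoxide adds to the strained carbonyl and the hemiketal anion opens the C18–C3 bond, so that C18 leaves the ring as the ester on C4 and ring A appears in its final size by contraction of the seven-membered ring. The closest known reaction is the Favorskii rearrangement of 2-chloro-2-methylcycloalkanones to 1-methylcycloalkanecarboxylates. The only new stereocentre, C4, is controlled by the configuration of the C–Cl bond: inversion at C4 puts C18 on the β face that chlorine occupied and leaves the methyl α. The step needs this stereospecific closure rather than ionisation to a planar oxyallyl cation, and the non-polar aprotic medium is chosen to secure it (alcohol solvents are known to erase it). It also needs ring opening toward C3 (secondary rather than tertiary carbanion) and no dehydrochlorination, which is disfavoured toward C5 because Cl and H-5 are cis.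

Step 14
Reactants: 24 TMSE ester
Product: 25 15-hydroxy-ent-halima-1(10),13E-dien-18-oic acid
Conditions: TBAF (excess), THF, rt → 50 °C; aq. NH4Cl/HCl work-up
Reagents that add atoms: none
Why: Fluoride-induced β-elimination of the 2-(trimethylsilyl)ethyl ester, which does not need access to the hindered carbonyl, and desilylation of the TBDPS ether should occur in the same operation.

Step 15
Reactants: 25 15-hydroxy-ent-halima-1(10),13E-dien-18-oic acid
Product: 26 15-(propanoyloxy)-ent-halima-1(10),13E-dien-18-oic acid (target)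
Conditions: (EtCO)2O (1.2 equiv), pyridine, DMAP (cat.), CH2Cl2, 0 °C; then aq. NaHCO3, acidify
Reagents that add atoms: propanoic anhydride, CCC(=O)OC(=O)CC
Why: DMAP-catalysed acylation of the primary allylic alcohol; any mixed anhydride formed at the hindered tertiary acid should be hydrolysed back in the bicarbonate work-up.

Compound list

1 | but-2-yn-1-ol | CC#CCO | starting material
2 | tert-butyl(but-2-yn-1-yloxy)diphenylsilane | CC#CCO[Si](c1ccccc1)(c1ccccc1)C(C)(C)C | intermediate
3 | (E)-vinylzirconocene chloride, Zr on the methyl-bearing carbon, trans to CH2OTBDPS | C/C([Zr](Cl)(C1C=CC=C1)C1C=CC=C1)=C\CO[Si](c1ccccc1)(c1ccccc1)C(C)(C)C | intermediate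
4 | (E)-tert-butyl[(3-iodobut-2-en-1-yl)oxy]diphenylsilane | C/C(I)=C\CO[Si](c1ccccc1)(c1ccccc1)C(C)(C)C | intermediate
5 | methyl 3-oxopentanoate | CCC(=O)CC(=O)OC | starting material
6 | methyl 2-diazo-3-oxopentanoate | CCC(=O)C(=[N+]=[N-])C(=O)OC | intermediate
7 | methyl (Z)-3-[(tert-butyldimethylsilyl)oxy]-2-diazopent-3-enoate | C/C=C(\O[Si](C)(C)C(C)(C)C)C(=[N+]=[N-])C(=O)OC | intermediate
8 | 2-methylcyclohex-2-en-1-one | CC1=CCCCC1=O | starting material
9 | dimethylaluminium (3R)-2,3-dimethylcyclohex-1-en-1-olate | CC1=C(O[Al](C)C)CCC[C@H]1C | intermediate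
10 | (2R,3R)-2-(1-hydroxyethyl)-2,3-dimethylcyclohexan-1-one (carbinol epimers) | CC(O)[C@]1(C)C(=O)CCC[C@H]1C | intermediate
11 | (2S,3R)-2-ethenyl-2,3-dimethylcyclohexan-1-one | C=C[C@]1(C)C(=O)CCC[C@H]1C | intermediate
12 | 9-{2-[(1S,2R)-1,2-dimethyl-6-oxocyclohexyl]ethyl}-9-borabicyclo[3.3.1]nonane | B1(CC[C@]3(C)C(=O)CCC[C@H]3C)C2CCCC1CCC2 | intermediate
13 | (2S,3R)-2-[(3E)-5-(tert-butyldiphenylsilyloxy)-3-methylpent-3-en-1-yl]-2,3-dimethylcyclohexan-1-one | CC(C)(C)[Si](OC/C=C(\C)CC[C@]1(C)C(=O)CCC[C@H]1C)(c2ccccc2)c2ccccc2 | intermediate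
14 | potassium enolate of 13 (C10–O, C5=C10) | CC(C)(C)[Si](OC/C=C(\C)CC[C@]1(C)C([O-])=CCC[C@H]1C)(c2ccccc2)c2ccccc2.[K+] | intermediate
15 | (5R,6S)-6-[(3E)-5-(tert-butyldiphenylsilyloxy)-3-methylpent-3-en-1-yl]-5,6-dimethylcyclohex-1-en-1-yl trifluoromethanesulfonate | CC(C)(C)[Si](OC/C=C(\C)CC[C@]1(C)C(OS(=O)(=O)C(F)(F)F)=CCC[C@H]1C)(c2ccccc2)c2ccccc2 | intermediate
16 | (5R,6S)-1-ethenyl-6-[(3E)-5-(tert-butyldiphenylsilyloxy)-3-methylpent-3-en-1-yl]-5,6-dimethylcyclohex-1-ene | CC(C)(C)[Si](OC/C=C(\C)CC[C@]1(C)C(C=C)=CCC[C@H]1C)(c2ccccc2)c2ccccc2 | intermediate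
17 | methyl (1R,2S)-1-[(1Z)-1-(tert-butyldimethylsilyloxy)prop-1-en-1-yl]-2-(ring-B cyclohexenyl)cyclopropane-1-carboxylate (alkenyl groups cis) | CC(C)(C)[Si](OC/C=C(\C)CC[C@]1(C)C([C@@H]3C[C@]3(C(=O)OC)/C(O[Si](C)(C)C(C)(C)C)=C/C)=CCC[C@H]1C)(c2ccccc2)c2ccccc2 | intermediate
18 | seven-membered cycloadduct: ring C10=C1–C2H2–C3(CO2Me)=C18(OTBS)–C4H(α-Me)–C5(β-H), fused at C5–C10 to ring B (8α-Me, 9α-Me, 9β-side chain with 15-OTBDPS) | CC(C)(C)[Si](OC/C=C(\C)CC[C@]1(C)C2=CCC(C(=O)OC)=C(O[Si](C)(C)C(C)(C)C)[C@@H](C)[C@H]2CC[C@H]1C)(c3ccccc3)c3ccccc3 | intermediate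
19 | β-keto ester of 18 (C18 ketone, C3 methyl ester, C3 epimers) | CC(C)(C)[Si](OC/C=C(\C)CC[C@]1(C)C2=CCC(C(=O)OC)C(=O)[C@@H](C)[C@H]2CC[C@H]1C)(c3ccccc3)c3ccccc3 | intermediate
20 | seven-membered ketone: ring C10=C1–C2H2–C3H2–C18(=O)–C4H(α-Me)–C5(β-H) (C4 epimer equally usable) | CC(C)(C)[Si](OC/C=C(\C)CC[C@]1(C)C2=CCCC(=O)[C@@H](C)[C@H]2CC[C@H]1C)(c3ccccc3)c3ccccc3 | intermediate
21 | trimethylsilyl enol ether of 20 (C18(OTMS)=C4) | CC(C)(C)[Si](OC/C=C(\C)CC[C@]1(C)C2=CCCC(O[Si](C)(C)C)=C(C)[C@H]2CC[C@H]1C)(c3ccccc3)c3ccccc3 | intermediate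
22 | 4β-chloro-4α-methyl seven-membered ketone (Cl cis to H-5) | CC(C)(C)[Si](OC/C=C(\C)CC[C@]1(C)C2=CCCC(=O)[C@](C)(Cl)[C@H]2CC[C@H]1C)(c3ccccc3)c3ccccc3 | intermediate
23 | cyclopropanone bridging C3 and C4 on the β face of ring A (4α-Me) | CC(C)(C)[Si](OC/C=C(\C)CC[C@]1(C)C2=CC[C@@H]3C(=O)[C@]3(C)[C@H]2CC[C@H]1C)(c4ccccc4)c4ccccc4 | intermediate
24 | 2-(trimethylsilyl)ethyl 15-(tert-butyldiphenylsilyloxy)-ent-halima-1(10),13E-dien-18-oate | CC(C)(C)[Si](OC/C=C(\C)CC[C@]1(C)C2=CCC[C@](C)(C(=O)OCC[Si](C)(C)C)[C@H]2CC[C@H]1C)(c3ccccc3)c3ccccc3 | intermediate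
25 | 15-hydroxy-ent-halima-1(10),13E-dien-18-oic acid | OC/C=C(\C)CC[C@]1(C)C2=CCC[C@](C)(C(=O)O)[C@H]2CC[C@H]1C | intermediate
26 | (4S,5S,8R,9S)-15-(propanoyloxy)-ent-halima-1(10),13E-dien-18-oic acid | CCC(=O)OC/C=C(\C)CC[C@]1(C)C2=CCC[C@](C)(C(=O)O)[C@H]2CC[C@H]1C | target

Total step count: 15. Longest linear sequence: 11 steps (steps 5–15, from 2-methylcyclohex-2-en-1-one).

Steps most likely to fail

1. Step 13 (key step). The tertiary chloride may ionise to a planar oxyallyl cation before the enolate closes, which would lose the stereochemical relay to C4. The alkoxide may instead add to the carbonyl and give an epoxy ether, or HCl may be lost toward the methyl group. The fallback sets out from 22 and returns at 25. Borohydride reduction of the ketone would give chlorohydrin F1. A silver(I)-assisted semipinacol rearrangement (AgBF4, CH2Cl2), in which C3 migrates from the carbinol carbon C18 to C4 anti to the departing chloride, would contract the ring to the ring-A aldehyde F2, with the formyl group on the face the chlorine occupied. Pinnick oxidation (NaClO2, NaH2PO4, 2-methylbut-2-ene) would give the silyl-protected acid F3, and TBAF would then give 25.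

2. Step 12. Chlorine may be delivered to the C6 face of the enol ether (poor facial selectivity), or to C3 through the less substituted enol ether (poor regioselectivity). The fallback sets out from 18 (through β-keto ester 19, first stage of step 11) and returns at 24. NCS would chlorinate the β-keto ester at C3, anti to the adjacent Cope-derived C4 methyl group, to give chloro keto ester F4. Favorskii contraction with TMSCH2CH2ONa in ether (enolisation now at C4, ring opening toward the ester-stabilised C3 carbanion) would give diester F5, with the C18 ester on the face the C3 chlorine occupied. Selective LiOH saponification of the less hindered secondary methyl ester would give acid F6, and photoredox hydrodecarboxylation (acridinium photocatalyst, thiol co-catalyst, blue light) would give 24.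

3. Step 10. A mismatched catalyst/substrate pairing may erode facial control at C5, the carbenoid may insert into the allylic C–H bonds next to the silyl ether, or the Cope rearrangement may stall at the cyclopropane. The fallback sets out from 16 and returns at 20. Gold(I)-catalysed 1,2-acyloxy migration of but-3-yn-2-yl pivalate F7 (from but-3-yn-2-ol and pivaloyl chloride) would generate a vinylgold carbenoid that cyclopropanates the terminal vinyl group cis-selectively. Cope rearrangement would give enol pivalate F8, and methanolysis (K2CO3, MeOH) would give 20; the C4 configuration is immaterial at this stage.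

Further compounds

F1 | step 13 | chlorohydrin of 22 (C18 carbinol, 4β-Cl, 4α-Me; carbinol epimers) | CC(C)(C)[Si](OC/C=C(\C)CC[C@]1(C)C2=CCCC(O)[C@](C)(Cl)[C@H]2CC[C@H]1C)(c3ccccc3)c3ccccc3
F2 | step 13 | 15-(tert-butyldiphenylsilyloxy)-ent-halima-1(10),13E-dien-18-al | CC(C)(C)[Si](OC/C=C(\C)CC[C@]1(C)C2=CCC[C@](C)(C=O)[C@H]2CC[C@H]1C)(c3ccccc3)c3ccccc3
F3 | step 13 | 15-(tert-butyldiphenylsilyloxy)-ent-halima-1(10),13E-dien-18-oic acid | CC(C)(C)[Si](OC/C=C(\C)CC[C@]1(C)C2=CCC[C@](C)(C(=O)O)[C@H]2CC[C@H]1C)(c3ccccc3)c3ccccc3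
F4 | step 12 | 3β-chloro β-keto ester (C3: Cl and CO2Me; C18 ketone; 4α-Me) | CC(C)(C)[Si](OC/C=C(\C)CC[C@]1(C)C2=CC[C@@](Cl)(C(=O)OC)C(=O)[C@@H](C)[C@H]2CC[C@H]1C)(c3ccccc3)c3ccccc3
F5 | step 12 | ring-A diester: C4 2-(trimethylsilyl)ethyl ester (β) and C3 methyl ester (C3 epimers) | CC(C)(C)[Si](OC/C=C(\C)CC[C@]1(C)C2=CCC(C(=O)OC)[C@](C)(C(=O)OCC[Si](C)(C)C)[C@H]2CC[C@H]1C)(c3ccccc3)c3ccccc3
F6 | step 12 | ring-A C3 carboxylic acid, C4 2-(trimethylsilyl)ethyl ester | CC(C)(C)[Si](OC/C=C(\C)CC[C@]1(C)C2=CCC(C(=O)O)[C@](C)(C(=O)OCC[Si](C)(C)C)[C@H]2CC[C@H]1C)(c3ccccc3)c3ccccc3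
F7 | step 10 | but-3-yn-2-yl 2,2-dimethylpropanoate | CC(OC(=O)C(C)(C)C)C#C
F8 | step 10 | enol pivalate cycloadduct (ring C10=C1–C2H2–C3H=C18(OPiv)–C4H(Me)–C5(β-H)) | CC(C)(C)[Si](OC/C=C(\C)CC[C@]1(C)C2=CCC=C(OC(=O)C(C)(C)C)[C@@H](C)[C@H]2CC[C@H]1C)(c3ccccc3)c3ccccc3
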